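**Retrosynthetic overview**

1. The strategy rests on the 4-alkoxy-2-pyranone ring of the coumarin (O1–C2(=O)–C3=C4, fused to the arene at C4a/C8a, C5 methyl peri to C4). C4 with its ether oxygen is read as the carbonyl carbon of a 6-methylsalicylate ester of the chain alcohol, O1 as the phenol oxygen, and C2–C3 as a two-carbon ketene unit.
2. Last disconnection: C7'–OOH and the E C5'=C6' alkene come from a prenyl terminus by singlet-oxygen ene reaction, after desilylation of C4'–OH.
3. Key disconnection: O1–C2 and C3=C4 by addition of the salicylate phenol to ketenylidenetriphenylphosphorane and intramolecular Wittig olefination of the ester carbonyl. The ester C–O bond comes from a Mitsunobu reaction of 6-methylsalicylic acid.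
4. Chain: prenyl acetate → E-enal (SeO2) → asymmetric allylboration (sets C4' as R) → TBS ether → cross-metathesis to the prenyl group → deacetylation.
5. Ring order: the benzene ring is bought; the pyranone ring is the only ring formed (step 7).

Key step: step 7

Assumption: primed locants C1'–C8' denote the side chain (C1' on the coumarin oxygen). The allylborane made from (+)-Ipc2BOMe (derived from (−)-α-pinene) is taken to deliver allyl to the Re face of aldehyde 2, as with simple aldehydes; if the sense proved opposite, the enantiomeric borane would be used.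

**Route**

Step 1
Reactants: 1 prenyl acetate (3-methylbut-2-en-1-yl acetate)
Product: 2 (2E)-3-methyl-4-oxobut-2-en-1-yl acetate
Conditions: SeO2 (1.2 equiv), 1,4-dioxane, 90 °C
Reagents that add atoms: selenium dioxide, O=[Se]=O
Why: Riley allylic oxidation (ene reaction, then [2,3]-sigmatropic shift) attacks the methyl group trans to the CH2OAc branch of the trisubstituted alkene and carries it on to the aldehyde, so the E-enal should result with the acetate untouched.

Step 2
Reactants: 2 (2E)-3-methyl-4-oxobut-2-en-1-yl acetate
Product: 4 (2E,4R)-4-hydroxy-3-methylhepta-2,6-dien-1-yl acetate, via diisopinocampheylborinate ester 3 (not isolated)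
Conditions: (+)-Ipc2BOMe, allylMgBr (0.95 equiv to boron), Et2O, 0 °C → rt; then 2, −78 °C; then 30% H2O2, pH 7 buffer, MeOH, 0 °C → rt
Reagents that add atoms: allylmagnesium bromide, C=CC[Mg]Br
Why: Brown asymmetric allylboration through a closed six-membered chair transition state, in which the isopinocampheyl groups should steer the allyl group to the Re face of the aldehyde and set C4 as R; the borane reacts with the aldehyde far faster than with the acetate at −78 °C, and the buffered peroxide work-up frees the alcohol without ester hydrolysis.

Step 3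
Reactants: 4 (2E,4R)-4-hydroxy-3-methylhepta-2,6-dien-1-yl acetate
Product: 5 (2E,4R)-4-(tert-butyldimethylsilyloxy)-3-methylhepta-2,6-dien-1-yl acetate
Conditions: TBSCl, imidazole, DMF, rt
Reagents that add atoms: tert-butyldimethylsilyl chloride, CC(C)(C)[Si](C)(C)Cl
Why: Imidazole-promoted silylation masks the only hydroxyl, so that later only the phenol can add to the ylide; the acetate and the C4 configuration are not affected.

Step 4
Reactants: 5 (2E,4R)-4-(tert-butyldimethylsilyloxy)-3-methylhepta-2,6-dien-1-yl acetate
Product: 6 (2E,4R)-4-(tert-butyldimethylsilyloxy)-3,7-dimethylocta-2,6-dien-1-yl acetate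
Conditions: Grubbs II (5 mol %), 2-methyl-2-butene/CH2Cl2, rt → 35 °C
Reagents that add atoms: 2-methyl-2-butene, CC=C(C)C
Why: Olefin cross-metathesis, in which the monosubstituted C6=C7 alkene is the only one the ruthenium carbene engages readily; the large excess of 2-methyl-2-butene converts it into the prenyl terminus while the hindered trisubstituted C2=C3 alkene stays out.

Step 5
Reactants: 6 (2E,4R)-4-(tert-butyldimethylsilyloxy)-3,7-dimethylocta-2,6-dien-1-yl acetate
Product: 7 (2E,4R)-4-(tert-butyldimethylsilyloxy)-3,7-dimethylocta-2,6-dien-1-ol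
Conditions: K2CO3, MeOH, 0 °C → rt
Reagents that add atoms: none
Why: Base-catalysed methanolysis (transesterification) removes the primary acetate, and the secondary TBS ether is stable to K2CO3/MeOH.

Step 6
Reactants: 7 (2E,4R)-4-(tert-butyldimethylsilyloxy)-3,7-dimethylocta-2,6-dien-1-ol; 8 2-hydroxy-6-methylbenzoic acid (6-methylsalicylic acid)
Product: 9 (2E,4R)-4-(tert-butyldimethylsilyloxy)-3,7-dimethylocta-2,6-dien-1-yl 2-hydroxy-6-methylbenzoate
Conditions: PPh3, DIAD, THF, 0 °C → rt
Reagents that add atoms: none
Why: Mitsunobu esterification, in which the carboxylic acid (far more acidic than the hydrogen-bonded phenol) is the pronucleophile and displaces the primary allylic oxyphosphonium at C1' by SN2; this suits a 2,6-disubstituted benzoic acid because the acid reacts through oxygen and its hindered carbonyl is never attacked.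

Step 7
Reactants: 9 (2E,4R)-4-(tert-butyldimethylsilyloxy)-3,7-dimethylocta-2,6-dien-1-yl 2-hydroxy-6-methylbenzoate; 10 ketenylidenetriphenylphosphorane
Product: 12 4-{[(2E,4R)-4-(tert-butyldimethylsilyloxy)-3,7-dimethylocta-2,6-dien-1-yl]oxy}-5-methyl-2H-chromen-2-one, via aryl ester ylide 11 (not isolated)
Conditions: Ph3P=C=C=O (1.2 equiv), toluene, 70–80 °C
Reagents that add atoms: none
Why: The phenol O–H of 9 adds across the C=C of the cumulated ylide to give the aryl (triphenylphosphoranylidene)acetate 11 (O1–C2 bond); its stabilised ylide carbon then attacks the neighbouring benzoate carbonyl, and the oxaphosphetane collapses with loss of Ph3P=O to leave the C3=C4 enol ether of the 2-pyranone. The closest known reaction type is the domino addition/intramolecular Wittig olefination of hydroxy esters with this ylide, established for α-hydroxy esters (giving tetronates) and for salicylates (giving 4-alkoxycoumarins). The six-membered ring closes in 6-exo-trig mode, the attacked C=O being exocyclic to the forming ring. No stereocentre is formed, and C4' is remote from the reacting carbonyl and carries no activated hydrogen, so its configuration is untouched. Chemoselectivity is secured because the phenol is the only free O–H (C4'–OH is silylated) and because the chain oxygen is already bonded to the future C4 as an ester, which removes any O- versus C3-alkylation question; the ortho oxygen and the C6 methyl twist the ester out of the arene plane and turn its π face toward the ylide. The temperature is held at or below 80 °C so that the new 4-allyloxycoumarin does not undergo Claisen rearrangement to C3.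

Step 8
Reactants: 12 4-{[(2E,4R)-4-(tert-butyldimethylsilyloxy)-3,7-dimethylocta-2,6-dien-1-yl]oxy}-5-methyl-2H-chromen-2-one
Product: 13 4-{[(2E,4R)-4-hydroxy-3,7-dimethylocta-2,6-dien-1-yl]oxy}-5-methyl-2H-chromen-2-one
Conditions: HF·pyridine, pyridine, THF, 0 °C → rt
Reagents that add atoms: none
Why: Fluoride-mediated cleavage of the silyl ether (driven by Si–F bond formation); buffered HF·pyridine should spare the lactone, the enol ether and the allylic C1'–O bond.

Step 9
Reactants: 13 4-{[(2E,4R)-4-hydroxy-3,7-dimethylocta-2,6-dien-1-yl]oxy}-5-methyl-2H-chromen-2-one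
Product: 14 4-{[(2E,4R,5E)-7-hydroperoxy-4-hydroxy-3,7-dimethylocta-2,5-dien-1-yl]oxy}-5-methyl-2H-chromen-2-one
Conditions: O2, TPP (cat.), white LED, CH2Cl2, 0 °C; silica chromatography, no reductive work-up
Reagents that add atoms: oxygen, O=O
Why: Schenck ene reaction of singlet oxygen, which should pick the electron-rich trialkyl C6'=C7' alkene over the C2'=C3' alkene (deactivated by two allylic oxygens) and the vinylogous-carbonate C3=C4; abstraction of a C5' hydrogen places the hydroperoxide on C7' and shifts the alkene to C5'=C6' with E geometry, C4' is not touched, and the regioisomeric secondary hydroperoxide from methyl-hydrogen abstraction is removed by chromatography.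

**Compound list**

1 | prenyl acetate (3-methylbut-2-en-1-yl acetate) | CC(C)=CCOC(C)=O | starting material
2 | (2E)-3-methyl-4-oxobut-2-en-1-yl acetate | C/C(=C\COC(C)=O)C=O | intermediate
3 | (2E,4R)-4-[(diisopinocampheylboranyl)oxy]-3-methylhepta-2,6-dien-1-yl acetate | C/C(=C\COC(C)=O)[C@H](OB([C@H]1C[C@H]2C[C@@H]([C@@H]1C)C2(C)C)[C@H]1C[C@H]2C[C@@H]([C@@H]1C)C2(C)C)CC=C | intermediate (not isolated)
4 | (2E,4R)-4-hydroxy-3-methylhepta-2,6-dien-1-yl acetate | C/C(=C\COC(C)=O)[C@H](O)CC=C | intermediate
5 | (2E,4R)-4-(tert-butyldimethylsilyloxy)-3-methylhepta-2,6-dien-1-yl acetate | C/C(=C\COC(C)=O)[C@H](O[Si](C)(C)C(C)(C)C)CC=C | intermediate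
6 | (2E,4R)-4-(tert-butyldimethylsilyloxy)-3,7-dimethylocta-2,6-dien-1-yl acetate | C/C(=C\COC(C)=O)[C@H](O[Si](C)(C)C(C)(C)C)CC=C(C)C | intermediate
7 | (2E,4R)-4-(tert-butyldimethylsilyloxy)-3,7-dimethylocta-2,6-dien-1-ol | C/C(=C\CO)[C@H](O[Si](C)(C)C(C)(C)C)CC=C(C)C | intermediate
8 | 2-hydroxy-6-methylbenzoic acid | Cc1cccc(O)c1C(=O)O | starting material
9 | (2E,4R)-4-(tert-butyldimethylsilyloxy)-3,7-dimethylocta-2,6-dien-1-yl 2-hydroxy-6-methylbenzoate | C/C(=C\COC(=O)c1c(C)cccc1O)[C@H](O[Si](C)(C)C(C)(C)C)CC=C(C)C | intermediate
10 | ketenylidenetriphenylphosphorane | O=C=C=P(c1ccccc1)(c1ccccc1)c1ccccc1 | starting material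
11 | (2E,4R)-4-(tert-butyldimethylsilyloxy)-3,7-dimethylocta-2,6-dien-1-yl 2-methyl-6-{[(triphenylphosphoranylidene)acetyl]oxy}benzoate | C/C(=C\COC(=O)c1c(C)cccc1OC(=O)C=P(c1ccccc1)(c1ccccc1)c1ccccc1)[C@H](O[Si](C)(C)C(C)(C)C)CC=C(C)C | intermediate (not isolated)
12 | 4-{[(2E,4R)-4-(tert-butyldimethylsilyloxy)-3,7-dimethylocta-2,6-dien-1-yl]oxy}-5-methyl-2H-chromen-2-one | C/C(=C\COc1cc(=O)oc2cccc(C)c12)[C@H](O[Si](C)(C)C(C)(C)C)CC=C(C)C | intermediate
13 | 4-{[(2E,4R)-4-hydroxy-3,7-dimethylocta-2,6-dien-1-yl]oxy}-5-methyl-2H-chromen-2-one | C/C(=C\COc1cc(=O)oc2cccc(C)c12)[C@H](O)CC=C(C)C | intermediate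
14 | 4-{[(2E,4R,5E)-7-hydroperoxy-4-hydroxy-3,7-dimethylocta-2,5-dien-1-yl]oxy}-5-methyl-2H-chromen-2-one | C/C(=C\COc1cc(=O)oc2cccc(C)c12)[C@H](O)/C=C/C(C)(C)OO | target

**Step count**

Total: 9 steps. Longest linear sequence: 9 steps (1 → 14); compounds 8 and 10 enter as bought.

**Steps most likely to fail, with fallbacks**

Step 7. The ylide carbon may be too slow to olefinate the weakly electrophilic, doubly ortho-substituted aryl ester below the temperature at which the allyl enol ether product begins its [3,3] shift, so the sequence may stall at the ester ylide or drift into Claisen rearrangement. The fallback sets out from alcohol 7 and moves ring formation away from the chain. Commercial 1-(2-hydroxy-6-methylphenyl)ethan-1-one F1 would be condensed with diethyl carbonate (NaH, toluene, reflux; Claisen condensation and lactonisation) to give 4-hydroxy-5-methyl-2H-chromen-2-one F2. F2 would then be O-alkylated with 7 under Mitsunobu conditions (PPh3, DIAD, THF, 0 °C → rt), which favour O- over C3-alkylation for 4-hydroxycoumarins, and any isomeric by-product would be removed by chromatography. The fallback comes back to the route at 12.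

Step 9. Hydrogen abstraction may be unselective between the C5' methylene and the methyl groups, a hydroxyl-directed ene reaction may compete at C2'=C3', and the polar hydroperoxy alcohols may be lost during separation. The fallback sets out from silyl ether 12 and changes the order of the end game. Photooxygenation (O2, TPP, visible light, CH2Cl2, 0 °C) of 12, which has no free hydroxyl to direct singlet oxygen to C2'=C3', should give 4-{[(2E,4R,5E)-4-(tert-butyldimethylsilyloxy)-7-hydroperoxy-3,7-dimethylocta-2,5-dien-1-yl]oxy}-5-methyl-2H-chromen-2-one F3, which is less polar and easier to separate from its regioisomer. HF·pyridine in pyridine/THF then removes the silyl group, and the fallback comes back to the route at 14.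

Step 6. Under Mitsunobu conditions the phenol may compete as the nucleophile, the allylic oxyphosphonium may be attacked in the SN2' sense, or the hindered acid may react sluggishly. The fallback sets out from 7 and separates activation from esterification. An Appel reaction (CBr4, PPh3, CH2Cl2, 0 °C) would give tert-butyl{[(2E,4R)-1-bromo-3,7-dimethylocta-2,6-dien-4-yl]oxy}dimethylsilane F4. F4 would then alkylate the carboxylate of 8 (KHCO3, DMF, rt), conditions under which the phenol stays protonated. The fallback comes back to the route at 9.

**Further compounds**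

F1 | step 7 | 1-(2-hydroxy-6-methylphenyl)ethan-1-one | CC(=O)c1c(C)cccc1O
F2 | step 7 | 4-hydroxy-5-methyl-2H-chromen-2-one | Cc1cccc2oc(=O)cc(O)c12
F3 | step 9 | 4-{[(2E,4R,5E)-4-(tert-butyldimethylsilyloxy)-7-hydroperoxy-3,7-dimethylocta-2,5-dien-1-yl]oxy}-5-methyl-2H-chromen-2-one | C/C(=C\COc1cc(=O)oc2cccc(C)c12)[C@H](O[Si](C)(C)C(C)(C)C)/C=C/C(C)(C)OO
F4 | step 6 | tert-butyl{[(2E,4R)-1-bromo-3,7-dimethylocta-2,6-dien-4-yl]oxy}dimethylsilane | C/C(=C\CBr)[C@H](O[Si](C)(C)C(C)(C)C)CC=C(C)C
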